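**Retrosynthetic overview**

- Numbering: C1–C2 carry the oxirane (CH3 on C2). C3–C5 are CH2, C6 is CMe2, C7 is CHOBz, C8=C9 bears CO2H on C9 (C7 and C10 cis), and C10–C11 are CH2. C1–C11 form the single eleven-membered carbocycle.
- Feature: inside that ring the quaternary gem-dimethyl carbon C6 is bonded directly to the oxygen-bearing stereocentre C7. Cutting C6–C7 gives a C7 enal and a C4–C5–C6 allylmetal that reacts at its dimethyl end, so one carbonyl addition makes C6, C7 and the ring.
- Endgame, in retrosynthetic order: the acid comes from a 2-(trimethylsilyl)ethyl ester, the C4–C5 single bond from hydrogenation of the alkene left by the allyl transposition, the oxirane from chiral-dioxirane epoxidation of C1=C2, and the benzoate from the C7 carbinol.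
- The open-chain bromo enal comes from geranyl bromide (C11, C1–C6), methyl acetoacetate (C7–C10) and CO (carboxyl carbon). Dianion γ-alkylation, E enol triflate formation, reduction and carbonylation fix C8=C9. Halohydrin, oxirane and selenoxide elimination move the terminal alkene to C4=C5 with oxygen on C6.
- Ring order: the eleven-membered carbocycle first (step 9), the oxirane second (step 11).

Key step: step 9

Assumption: the L-configured ketone of step 11 (mirror image of the usual D-fructose-derived epoxidation ketone, otherwise made from L-sorbose) and both antipodes of the bis(oxazoline) of step 9 are treated as purchasable reagents.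

**Step 1**
Reactants: 1 geranyl bromide, (2E)-1-bromo-3,7-dimethylocta-2,6-diene; 2 methyl acetoacetate
Product: 4 methyl (6E)-7,11-dimethyl-3-oxododeca-6,10-dienoate, via dilithio dianion 3 (not isolated)
Conditions: 2, LiN(i-Pr)2 (2.1 equiv), THF, 0 °C; then 1, 0 °C → rt; 1 M HCl quench
Reagents that add atoms: lithium diisopropylamide, [Li+].CC(C)[N-]C(C)C (lithium of 3 only)
Why: γ-Alkylation of an acetoacetate dianion: the terminal carbanion of 3 is the more nucleophilic site and displaces the primary allylic bromide by SN2 without touching the E alkene, which joins C10 to C11 and lays down the whole C7–C11/C1–C6 chain.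

**Step 2**
Reactants: 4 methyl (6E)-7,11-dimethyl-3-oxododeca-6,10-dienoate
Product: 5 methyl (2E,6E)-7,11-dimethyl-3-(trifluoromethylsulfonyloxy)dodeca-2,6,10-trienoate
Conditions: Tf2O, 25% aq. Me4NOH, hexanes, 5 °C
Reagents that add atoms: trifluoromethanesulfonic anhydride, O=S(=O)(OS(=O)(=O)C(F)(F)F)C(F)(F)F
Why: O-Sulfonylation of a β-keto ester enolate under Schotten–Baumann-type two-phase conditions: with the non-coordinating Me4N+ counter-ion the enolate cannot chelate and is trapped in its extended form as the E enol triflate, with OTf trans and C10 cis to the ester carbon C7, which is the C8=C9 geometry of the target.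

**Step 3**
Reactants: 5 methyl (2E,6E)-7,11-dimethyl-3-(trifluoromethylsulfonyloxy)dodeca-2,6,10-trienoate
Product: 6 (2E,6E)-1-hydroxy-7,11-dimethyldodeca-2,6,10-trien-3-yl trifluoromethanesulfonate
Conditions: i-Bu2AlH (2.5 equiv), CH2Cl2, −78 °C; aq. potassium sodium tartrate
Reagents that add atoms: none
Why: 1,2-Reduction of a conjugated ester to the allylic alcohol with i-Bu2AlH, which leaves the vinyl triflate and the alkene geometry untouched at low temperature and brings C7 to the alcohol level before the second carboxyl carbon arrives, so the two never have to be told apart.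

**Step 4**
Reactants: 6 (2E,6E)-1-hydroxy-7,11-dimethyldodeca-2,6,10-trien-3-yl trifluoromethanesulfonate
Product: 8 (2E,6E)-10,11-epoxy-1-hydroxy-7,11-dimethyldodeca-2,6-dien-3-yl trifluoromethanesulfonate (racemic), via bromohydrin 7 (not isolated)
Conditions: N-bromosuccinimide (1.05 equiv), THF–H2O, 0 °C; crude, then K2CO3, MeOH, 0 °C → rt
Reagents that add atoms: N-bromosuccinimide, O=C1CCC(=O)N1Br (bromine of 7 only); water, O
Why: Electrophilic bromohydrin formation followed by base-induced oxirane closure: in the water-rich medium the bromonium ion forms preferentially at the least hindered chain-end alkene C5=C6 (C8=C9 is switched off by the triflate, C1=C2 is the more encumbered internal alkene), water opens it at tertiary C6 and carbonate closes the ring, and the new C5 stereocentre is racemic and disappears in step 5.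

**Step 5**
Reactants: 8 (2E,6E)-10,11-epoxy-1-hydroxy-7,11-dimethyldodeca-2,6-dien-3-yl trifluoromethanesulfonate
Product: 11 (2E,6E,9E)-1,11-dihydroxy-7,11-dimethyldodeca-2,6,9-trien-3-yl trifluoromethanesulfonate, via hydroxy selenide 9 (not isolated), via selenoxide 10 (not isolated)
Conditions: PhSeSePh, NaBH4, EtOH, rt → 50 °C; then 30% H2O2 (3 equiv), pyridine, THF, 0 °C → rt
Reagents that add atoms: diphenyl diselenide, c1ccc(cc1)[Se][Se]c1ccccc1 (PhSe of 9 and 10 only); hydrogen peroxide, OO (selenoxide oxygen of 10 only)
Why: Selenolate opening of an oxirane and selenoxide syn elimination: PhSe− attacks the less substituted C5 by SN2, and the derived selenoxide can only eliminate towards C4–H because C6 bears no hydrogen, which gives the E C4=C5 alkene with the tertiary alcohol on C6 (the C4–C5–C6 allyl unit), while pyridine and the limited peroxide keep C1=C2 from being epoxidised.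

**Step 6**
Reactants: 11 (2E,6E,9E)-1,11-dihydroxy-7,11-dimethyldodeca-2,6,9-trien-3-yl trifluoromethanesulfonate
Product: 12 2-(trimethylsilyl)ethyl (2E)-4-hydroxy-2-[(3E,6E)-8-hydroxy-4,8-dimethylnona-3,6-dien-1-yl]but-2-enoate
Conditions: Pd(OAc)2 (5 mol %), PPh3 (10 mol %), CO (1 atm), Me3SiCH2CH2OH (10 equiv), Et3N, DMF, 50 °C
Reagents that add atoms: carbon monoxide, [C-]#[O+]; 2-(trimethylsilyl)ethanol, C[Si](C)(C)CCO
Why: Palladium-catalysed alkoxycarbonylation of a vinyl triflate: oxidative addition to zerovalent palladium, CO insertion and alcoholysis by the large excess of external alcohol go with retention of geometry and place the carboxyl carbon on C9 trans to C7 (so no C7 alcohol of the route can lactonise), and the silylethyl ester is chosen because fluoride removes it beside a benzoate and an oxirane, which a methyl ester would not allow.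

**Step 7**
Reactants: 12 2-(trimethylsilyl)ethyl (2E)-4-hydroxy-2-[(3E,6E)-8-hydroxy-4,8-dimethylnona-3,6-dien-1-yl]but-2-enoate
Product: 13 2-(trimethylsilyl)ethyl (2E)-2-[(3E,6E)-8-hydroxy-4,8-dimethylnona-3,6-dien-1-yl]-4-oxobut-2-enoate
Conditions: activated MnO2 (excess), CH2Cl2, rt
Reagents that add atoms: none
Why: Chemoselective allylic alcohol oxidation on MnO2: only the primary allylic C7 carbinol can be oxidised, the tertiary C6 alcohol cannot, and the neutral heterogeneous medium leaves the C8=C9 geometry untouched.

**Step 8**
Reactants: 13 2-(trimethylsilyl)ethyl (2E)-2-[(3E,6E)-8-hydroxy-4,8-dimethylnona-3,6-dien-1-yl]-4-oxobut-2-enoate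
Product: 14 2-(trimethylsilyl)ethyl (2E)-2-[(3E)-6-bromo-4,8-dimethylnona-3,7-dien-1-yl]-4-oxobut-2-enoate (racemic at C4)
Conditions: PBr3 (0.4 equiv), pyridine (cat.), Et2O, −30 → 0 °C; cold aq. NaHCO3 wash, used crude at once
Reagents that add atoms: phosphorus tribromide, BrP(Br)Br
Why: Allylic substitution with transposition through the bromophosphite: the tertiary allylic alcohol ionises readily and bromide settles on C4 to leave the more substituted C5=C6 alkene, the electron-poor enal and the ester do not react at this temperature, and the new C4 stereocentre (racemic) and any tertiary allylic isomer do not matter because both are erased when the allylmetal forms in step 9.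

**Step 9**
Reactants: 14 2-(trimethylsilyl)ethyl (2E)-2-[(3E)-6-bromo-4,8-dimethylnona-3,7-dien-1-yl]-4-oxobut-2-enoate
Product: 16 2-(trimethylsilyl)ethyl (7R,1E,4E,8E)-7-hydroxy-2,6,6-trimethylcycloundeca-1,4,8-triene-9-carboxylate, via allylchromium dichloride 15 (not isolated)
Conditions: CrCl2 (6 equiv), 2,2'-(cyclopropane-1,1-diyl)bis[cis-3a,8a-dihydro-8H-indeno[1,2-d]oxazole] (6.5 equiv, enantiomer chosen for the 7R configuration), 4 Å molecular sieves, THF, rt; 14 in THF added by syringe pump over 12 h (final 2 mM); aq. potassium sodium tartrate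
Reagents that add atoms: chromium dichloride, Cl[Cr]Cl (chromium and chlorine of 15 only)
Why: Proposed new method: two equivalents of divalent chromium reduce the C–Br bond of 14 through the delocalised C4–C5–C6 allyl radical to the trivalent σ-allylchromium 15, which carries the metal on the secondary carbon C4 whatever the allylic isomer or C4 configuration of the bromide and adds to the chromium-bound C7 aldehyde through C6 in a six-membered chair (SE2′), so that the C6–C7 bond, the quaternary C6, the C7 carbinol and a transposed C4=C5 alkene arise together. The closest known reactions are the ligand-free Nozaki–Hiyama–Kishi allyl bromide–aldehyde macrocyclisation, the γ-selective (reverse) prenylation of aldehydes by prenylchromium and the intermolecular enantioselective allylation of aldehydes by CrCl2–bis(oxazoline) complexes, and what has not been shown is their combination in an enantioselective medium-ring closure that builds a quaternary carbon. The eleven-membered ring closes in an 11-exo-trig mode (the C=O bond stays outside the new ring) under pseudo-high dilution. C7 is the only new stereocentre and is set by the twofold-symmetric ligand on chromium, which has to leave the Si face of the aldehyde open to give 7R, with no substrate stereocentre competing because C4 is lost in 15. The step needs attack through C6 rather than C4 (secured by the preference of chromium for the less substituted allyl terminus and by the higher strain of the alternative nine-membered ring), 1,2- rather than 1,4-addition to the enal (intrinsic to allylchromium reagents) and reduction of the bromide ahead of the ene-dicarbonyl unit (secured by the very weak, highly substituted allylic C–Br bond). The geometry of C4=C5, drawn E for an equatorial C3 in the chair, does not matter because step 12 saturates it.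

**Step 10**
Reactants: 16 2-(trimethylsilyl)ethyl (7R,1E,4E,8E)-7-hydroxy-2,6,6-trimethylcycloundeca-1,4,8-triene-9-carboxylate
Product: 17 2-(trimethylsilyl)ethyl (7R,1E,4E,8E)-7-benzoyloxy-2,6,6-trimethylcycloundeca-1,4,8-triene-9-carboxylate
Conditions: BzCl, 4-(dimethylamino)pyridine (0.2 equiv), pyridine, CH2Cl2, 0 → 40 °C
Reagents that add atoms: benzoyl chloride, O=C(Cl)c1ccccc1
Why: Nucleophile-catalysed acylation of the hindered neopentyl-type allylic alcohol through the N-benzoylpyridinium ion, with retention at C7 because the C–O bond is not touched, and placed before the epoxidation so that chloride and acylating agent never meet the oxirane.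

**Step 11**
Reactants: 17 2-(trimethylsilyl)ethyl (7R,1E,4E,8E)-7-benzoyloxy-2,6,6-trimethylcycloundeca-1,4,8-triene-9-carboxylate
Product: 18 2-(trimethylsilyl)ethyl (1S,2S,7R,4E,8E)-7-benzoyloxy-1,2-epoxy-2,6,6-trimethylcycloundeca-4,8-diene-9-carboxylate
Conditions: 1,2:4,5-di-O-isopropylidene-β-L-erythro-2,3-hexodiulo-2,6-pyranose (0.3–1 equiv), KHSO5 (as 2KHSO5·KHSO4·K2SO4, 1.2 equiv), K2CO3, Bu4NHSO4, aq. Na2B4O7 buffer (pH 10.5), MeCN–CH2(OMe)2, 0 °C
Reagents that add atoms: potassium peroxymonosulfate, [K+].[O-]S(=O)(=O)OO
Why: Shi epoxidation: the dioxirane from the L-configured ketone attacks the only electron-rich trisubstituted alkene C1=C2 (C8=C9 is electron-poor, C4=C5 is only disubstituted and shielded by C6) through the spiro transition state that turns E-trisubstituted alkenes into (S,S)-epoxides, and since the ring can turn either face of C1=C2 outwards the reagent should choose the face and set 1S and 2S in one suprafacial oxygen transfer.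

**Step 12**
Reactants: 18 2-(trimethylsilyl)ethyl (1S,2S,7R,4E,8E)-7-benzoyloxy-1,2-epoxy-2,6,6-trimethylcycloundeca-4,8-diene-9-carboxylate
Product: 19 2-(trimethylsilyl)ethyl (1S,2S,7R,8E)-7-benzoyloxy-1,2-epoxy-2,6,6-trimethylcycloundec-8-ene-9-carboxylate
Conditions: H2 (1–3 atm), RhCl(PPh3)3 (10 mol %), benzene–EtOH, rt
Reagents that add atoms: none
Why: Homogeneous hydrogenation with RhCl(PPh3)3 discriminates by substitution, so the disubstituted C4=C5 alkene is reduced while the trisubstituted, ester-conjugated and C7-shielded C8=C9 alkene is not, with C1=C2 already protected as the wanted oxirane, the oxirane, allylic benzoate and silyl ester inert, and no stereocentre formed.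

**Step 13**
Reactants: 19 2-(trimethylsilyl)ethyl (1S,2S,7R,8E)-7-benzoyloxy-1,2-epoxy-2,6,6-trimethylcycloundec-8-ene-9-carboxylate
Product: 21 (1S,2S,7R,8E)-7-benzoyloxy-1,2-epoxy-2,6,6-trimethylcycloundec-8-ene-9-carboxylic acid (CNP0377917.2), via tetrabutylammonium carboxylate 20 (not isolated)
Conditions: Bu4NF, THF, 0 °C → rt; then cold 0.5 M aq. citric acid (pH 4), EtOAc
Reagents that add atoms: tetrabutylammonium fluoride, CCCC[N+](CCCC)(CCCC)CCCC.[F-] (cation of 20 only)
Why: Fluoride-induced β-fragmentation of a 2-(trimethylsilyl)ethyl ester (attack at silicon, loss of ethene) frees the carboxylate under non-hydrolytic conditions that spare the benzoate and the oxirane, and the weakly acidic work-up protonates it without opening the acid-sensitive trisubstituted epoxide.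

**Compound list**

1 | geranyl bromide, (2E)-1-bromo-3,7-dimethylocta-2,6-diene | CC(C)=CCC/C(C)=C/CBr | starting material
2 | methyl acetoacetate | COC(=O)CC(C)=O | starting material
3 | dilithio dianion of methyl acetoacetate | [Li+].[Li+].C=C([O-])C=C([O-])OC | intermediate
4 | methyl (6E)-7,11-dimethyl-3-oxododeca-6,10-dienoate | COC(=O)CC(=O)CC/C=C(\C)CCC=C(C)C | intermediate
5 | methyl (2E,6E)-7,11-dimethyl-3-(trifluoromethylsulfonyloxy)dodeca-2,6,10-trienoate | COC(=O)/C=C(\CC/C=C(\C)CCC=C(C)C)OS(=O)(=O)C(F)(F)F | intermediate
6 | (2E,6E)-1-hydroxy-7,11-dimethyldodeca-2,6,10-trien-3-yl trifluoromethanesulfonate | OC/C=C(\CC/C=C(\C)CCC=C(C)C)OS(=O)(=O)C(F)(F)F | intermediate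
7 | (2E,6E)-10-bromo-1,11-dihydroxy-7,11-dimethyldodeca-2,6-dien-3-yl trifluoromethanesulfonate (racemic bromohydrin) | OC/C=C(\CC/C=C(\C)CCC(Br)C(C)(C)O)OS(=O)(=O)C(F)(F)F | intermediate
8 | (2E,6E)-10,11-epoxy-1-hydroxy-7,11-dimethyldodeca-2,6-dien-3-yl trifluoromethanesulfonate (racemic) | OC/C=C(\CC/C=C(\C)CCC1OC1(C)C)OS(=O)(=O)C(F)(F)F | intermediate
9 | (2E,6E)-1,11-dihydroxy-7,11-dimethyl-10-(phenylselanyl)dodeca-2,6-dien-3-yl trifluoromethanesulfonate (racemic) | OC/C=C(\CC/C=C(\C)CCC([Se]c1ccccc1)C(C)(C)O)OS(=O)(=O)C(F)(F)F | intermediate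
10 | selenoxide of 9 | OC/C=C(\CC/C=C(\C)CCC([Se](=O)c1ccccc1)C(C)(C)O)OS(=O)(=O)C(F)(F)F | intermediate
11 | (2E,6E,9E)-1,11-dihydroxy-7,11-dimethyldodeca-2,6,9-trien-3-yl trifluoromethanesulfonate | OC/C=C(\CC/C=C(\C)C/C=C/C(C)(C)O)OS(=O)(=O)C(F)(F)F | intermediate
12 | 2-(trimethylsilyl)ethyl (2E)-4-hydroxy-2-[(3E,6E)-8-hydroxy-4,8-dimethylnona-3,6-dien-1-yl]but-2-enoate | OC/C=C(\CC/C=C(\C)C/C=C/C(C)(C)O)C(=O)OCC[Si](C)(C)C | intermediate
13 | 2-(trimethylsilyl)ethyl (2E)-2-[(3E,6E)-8-hydroxy-4,8-dimethylnona-3,6-dien-1-yl]-4-oxobut-2-enoate | O=C/C=C(\CC/C=C(\C)C/C=C/C(C)(C)O)C(=O)OCC[Si](C)(C)C | intermediate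
14 | 2-(trimethylsilyl)ethyl (2E)-2-[(3E)-6-bromo-4,8-dimethylnona-3,7-dien-1-yl]-4-oxobut-2-enoate (racemic at C4; key-step precursor) | O=C/C=C(\CC/C=C(\C)CC(Br)C=C(C)C)C(=O)OCC[Si](C)(C)C | intermediate
15 | σ-allylchromium dichloride with the metal on C4 (bis(oxazoline) and THF on chromium omitted) | O=C/C=C(\CC/C=C(\C)CC([Cr](Cl)Cl)C=C(C)C)C(=O)OCC[Si](C)(C)C | intermediate
16 | 2-(trimethylsilyl)ethyl (7R,1E,4E,8E)-7-hydroxy-2,6,6-trimethylcycloundeca-1,4,8-triene-9-carboxylate (key-step product; C7 and C10 cis on C8=C9) | CC1(C)/C=C/C/C(C)=C/CC/C(C(=O)OCC[Si](C)(C)C)=C\[C@H]1O | intermediate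
17 | 2-(trimethylsilyl)ethyl (7R,1E,4E,8E)-7-benzoyloxy-2,6,6-trimethylcycloundeca-1,4,8-triene-9-carboxylate | CC1(C)/C=C/C/C(C)=C/CC/C(C(=O)OCC[Si](C)(C)C)=C\[C@H]1OC(=O)c1ccccc1 | intermediate
18 | 2-(trimethylsilyl)ethyl (1S,2S,7R,4E,8E)-7-benzoyloxy-1,2-epoxy-2,6,6-trimethylcycloundeca-4,8-diene-9-carboxylate | CC1(C)/C=C/C[C@]2(C)O[C@H]2CC/C(C(=O)OCC[Si](C)(C)C)=C\[C@H]1OC(=O)c1ccccc1 | intermediate
19 | 2-(trimethylsilyl)ethyl (1S,2S,7R,8E)-7-benzoyloxy-1,2-epoxy-2,6,6-trimethylcycloundec-8-ene-9-carboxylate | CC1(C)CCC[C@]2(C)O[C@H]2CC/C(C(=O)OCC[Si](C)(C)C)=C\[C@H]1OC(=O)c1ccccc1 | intermediate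
20 | tetrabutylammonium (1S,2S,7R,8E)-7-benzoyloxy-1,2-epoxy-2,6,6-trimethylcycloundec-8-ene-9-carboxylate | CCCC[N+](CCCC)(CCCC)CCCC.CC1(C)CCC[C@]2(C)O[C@H]2CC/C(C(=O)[O-])=C\[C@H]1OC(=O)c1ccccc1 | intermediate
21 | (1S,2S,7R,8E)-7-benzoyloxy-1,2-epoxy-2,6,6-trimethylcycloundec-8-ene-9-carboxylic acid (CNP0377917.2) | CC1(C)CCC[C@]2(C)O[C@H]2CC/C(C(=O)O)=C\[C@H]1OC(=O)c1ccccc1 | target

Total step count: 13.
Longest linear sequence: 13 steps (from 1 and 2).

**Steps most likely to fail**

**Step 9.**
- The strained closure may lose to intermolecular coupling or to protonation of the allylmetal.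
- Excess divalent chromium may reduce the ene-dicarbonyl unit.
- The ligated metal may react too slowly.
- The ligand may discriminate the aldehyde faces poorly. The sense has to be checked by Mosher ester analysis, and both antipodes of the ligand are equally available.
- The fallback separates ring formation from stereocontrol and uses only known chemistry. It sets out from 14.
- Ligand-free CrCl2 in THF–DMF under the same slow addition, the established achiral Nozaki–Hiyama–Kishi macrocyclisation, runs again through 15 and should give the racemic carbinol F1.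
- Dess–Martin periodinane (NaHCO3, CH2Cl2) oxidises it to the cross-conjugated 7-ketone F2.
- Corey–Bakshi–Shibata reduction follows, with (S)-1-methyl-3,3-diphenyltetrahydro-1H,3H-pyrrolo[1,2-c][1,3,2]oxazaborole and catecholborane in toluene at −78 °C. The quaternary C6 flank acts as the large group, so hydride should be delivered to give the 7R alcohol. The fallback comes back to the route at 16.

**Step 8.**
- The highly substituted allylic bromide may ionise during formation or handling. It may then lose HBr towards the doubly activated C3 methylene or be solvolysed in the wash.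
- The fallback gives up the bromide. It sets out from 13.
- SOCl2 in Et2O at −20 °C (SNi′ transposition through the chlorosulfite) should give the less ionisable secondary allylic chloride F3, which tolerates chromatography and cold storage.
- F3 is fed into the chromium closure in the presence of NaI, so the reactive halide exists only at the moment of use. It passes through the same 15 and comes back to the route at 16.

**Step 11.**
- The chiral dioxirane may be mismatched with the face that the rigid triene ring prefers to turn outwards, so that facial selectivity erodes. Oxidation may also spread to C4=C5.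
- The fallback inverts the order of the two steps. It sets out from 17.
- RhCl(PPh3)3/H2 first saturates C4=C5 to the 4,5-dihydro benzoate F4. Its ring has lost one rigid E alkene and flips more freely, and C1=C2 is then the only alkene a dioxirane can attack.
- Epoxidation of F4 with the same L-configured ketone and KHSO5 comes back to the route at 19.

**Further compounds**

F1 | step 9 | racemic 2-(trimethylsilyl)ethyl (1E,4E,8E)-7-hydroxy-2,6,6-trimethylcycloundeca-1,4,8-triene-9-carboxylate | CC1(C)/C=C/C/C(C)=C/CC/C(C(=O)OCC[Si](C)(C)C)=C\C1O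
F2 | step 9 | 2-(trimethylsilyl)ethyl (1E,4E,8E)-2,6,6-trimethyl-7-oxocycloundeca-1,4,8-triene-9-carboxylate | CC1(C)/C=C/C/C(C)=C/CC/C(C(=O)OCC[Si](C)(C)C)=C\C1=O
F3 | step 8 | 2-(trimethylsilyl)ethyl (2E)-2-[(3E)-6-chloro-4,8-dimethylnona-3,7-dien-1-yl]-4-oxobut-2-enoate (racemic) | O=C/C=C(\CC/C=C(\C)CC(Cl)C=C(C)C)C(=O)OCC[Si](C)(C)C
F4 | step 11 | 2-(trimethylsilyl)ethyl (7R,1E,8E)-7-benzoyloxy-2,6,6-trimethylcycloundeca-1,8-diene-9-carboxylate | CC1(C)CCC/C(C)=C/CC/C(C(=O)OCC[Si](C)(C)C)=C\[C@H]1OC(=O)c1ccccc1
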